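After 2.50 d the ochre run still holds 93.7% of its starting material and the red run 98.1%, so neither is short of it, and the percentages of target hide what the runs share.

| flask | starting material | solid reagent | free catalyst | remark | time |
|---|---|---|---|---|---|
| ochre | 0.25 M | 0.50 M | 0.25 mM | run made earlier |  |
| red | 1 M | 0.50 M | 0.25 mM | run made earlier |  |
| blue | 0.50 M | 0.25 M | 0.25 mM | run made earlier |  |
| flask | 0.50 M | 0.500 M | 0.25 mM |  | 2.5 d |

| run | time / d | target / % | starting material / % |
|---|---|---|---|
| ochre | 0.125 | 0.6 | 100.5 |
| ochre | 0.417 | 0 | 99.9 |
| ochre | 0.625 | 0.9 | 99.5 |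
| ochre | 1.04 | 1.8 | 98.4 |
| ochre | 1.67 | 4.2 | 97.1 |
| ochre | 2.08 | 4.8 | 94.7 |
| ochre | 2.50 | 6.0 | 93.7 |
| red | 0.208 | 0 | 100.6 |
| red | 0.333 | 0.3 | 100.5 |
| red | 0.500 | 0.1 | 99.8 |
| red | 0.625 | 0.8 | 100.2 |
| red | 1.04 | 0 | 99.7 |
| red | 1.67 | 1.4 | 98.7 |
| red | 2.50 | 1.5 | 98.1 |
| blue | 0.208 | 0.1 | 99.8 |
| blue | 0.625 | 0.6 | 99.7 |
| blue | 1.25 | 1.1 | 98.6 |
| blue | 1.67 | 2.4 | 98.3 |
| blue | 2.50 | 3.3 | 96.9 |

(readings scatter by 0.5 percentage points)

- target at 2.5 d, in percent of the starting material charged
- concentration of partner in solution at 2.5 d, in percent of saturation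

- as a solid, counted per litre of solution: solid reagent
- the numbers in the tables scatter by 0.5 percentage points (one standard deviation)
- at the start none of the solid reagent is in solution
- partner is what solid reagent becomes in solution

In concentration, c(target) at that time reads 0.0150 M in ochre, 0.0150 M in red and 0.0165 M in blue, though c(starting material) spans a factor of 4.00 and the solid loading a factor of 2.00. A rate containing neither charge integrates to c(target) = r(t − t_lag), with r and t_lag shared by the runs. At one time and with free catalyst held at 0.25 mM, then, one number serves: the make, the mean c(target) read at 2.5 d, 0.0155 M.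

Two chemists accept the make and quarrel over where partner stands in solution. The first says the solid keeps the solution near saturation while the catalyst works at full capacity. The second calls the passage from solid into solution the rate-limiting step: the catalyst takes partner as it arrives, and the solution stays far below saturation. Neither view changes the target, which I reckon as make over charge, 3.10%. I side with the second on partner, though the runs give no figure for it.

The forecast takes the first side, with 3.2% (2.7% to 3.8%) and 95% (78% to 100%), and says “By 2.5 d, partner should be close to saturation”.

The flask gives 3.09% of target, and partner stands at 0.00713 M, 10.5% of saturation.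

    partner + free catalyst → catalyst intermediate A (k = 3.40 L mol⁻¹ min⁻¹)
    catalyst intermediate A ⇌ catalyst intermediate B (K = 56.0, k = 1.20 min⁻¹)
    starting material + catalyst intermediate B ⇌ catalyst intermediate C (K = 1.40 L mol⁻¹, k = 3.10 L mol⁻¹ min⁻¹)
    catalyst intermediate C → by-product + catalyst intermediate D (k = 28.0 min⁻¹)
    catalyst intermediate D → free catalyst + target (k = 14.0 min⁻¹)
    solid reagent ⇌ partner, rate k6*(cs6 - [partner]) while solid is left; crystals form when [partner] > cs6 (solubility = 0.0680 M, k = 1.00 × 10⁻⁴ min⁻¹)

The first chemist's picture belongs to a run with every passage between the phases made instant, where target at 2.5 d reaches 29.3%. A neighbouring flask charged with 2.0 M of solid reagent, 4.00 equiv to the starting material, keeps the same make by the rule, so the reckoning again says 3.10%. It gives 3.09%, with partner at 0.00713 M.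

(All runs are simulated with constants of no real substance.)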